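Labdane numbering is used throughout.

## Retrosynthetic overview
- **Feature:** ring B carries oxygen on C6 and on C8, with only the C7 methylene between them. With C17 removed this is a 3-hydroxycyclohexanone, C6(OH)–C7H2–C8(=O).
- **Key disconnection, C6–C7:** carbocycle 20 is traced back to its 7-oxa analogue 18. This is a methyl pyranoside whose ring oxygen joins C6 and C8, with C7 attached to C8 as an exocyclic enol-ether methylene.
- **Precursor:** 18 comes from methoxy lactone 17, and 17 from aldehyde acid 16. C9–C10 is made by an enantioselective Ireland–Claisen shift of ester 10. The resulting C5=C6 methylene becomes the C6 aldehyde through an epoxide, so the side-chain vinyl group survives.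
- **Building blocks:** β-cyclocitral (ring A, C6, C20), (R)-linalool (C9, C11–C16, the C13 centre), CO2 (C8), Cp2TiMe2 (C7 and C17) and angelic acid.
- **Ring order:** ring A is bought, oxa ring B closes in step 12, and carbocyclic ring B closes in step 14. C17 and the 8α-OH follow, and the angelate is installed last.

Key step: step 14

Assumption: the enantiomer of the boron controller is chosen so that it delivers the (9R,10R) series drawn for 12; the sense of induction is to be verified on 12, and both enantiomers of the reagent are equally available.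

## Route

Step 1
Reactants: 1 (R)-(−)-linalool
Product: 2 (R)-3-(tert-butyldimethylsilyloxy)-3,7-dimethylocta-1,6-diene
Conditions: TBSOTf, 2,6-lutidine, CH2Cl2, 0 °C to rt
Reagents that add atoms: tert-butyldimethylsilyl triflate, CC(C)(C)[Si](C)(C)OS(=O)(=O)C(F)(F)F
Why: O-Silylation with a silyl triflate and a hindered pyridine base covers even this tertiary allylic alcohol without ionising it, and C13 keeps the (R) configuration that the target needs.

Step 2
Reactants: 2 (R)-3-(tert-butyldimethylsilyloxy)-3,7-dimethylocta-1,6-diene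
Product: 4 (R)-4-(tert-butyldimethylsilyloxy)-4-methylhex-5-en-1-ol, via aldehyde 3 (not isolated)
Conditions: O3 (1 equiv, Sudan Red 7B end point), CH2Cl2–MeOH, −78 °C; then NaBH4, −78 to 0 °C
Reagents that add atoms: ozone, [O-][O+]=O
Why: Chemoselective ozonolysis with reductive work-up: the trisubstituted C=C is far more electron-rich than the vinyl group beside the silyloxy carbon, so one equivalent of ozone cleaves only the former and its CH carbon becomes C9.

Step 3
Reactants: 4 (R)-4-(tert-butyldimethylsilyloxy)-4-methylhex-5-en-1-ol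
Product: 5 (R)-tert-butyl[(6-iodo-3-methylhex-1-en-3-yl)oxy]dimethylsilane
Conditions: I2, PPh3, imidazole, CH2Cl2, 0 °C
Reagents that add atoms: iodine, II
Why: Appel-type iodination of an unhindered primary alcohol under neutral conditions that leave the silyl ether and the vinyl group alone.

Step 4
Reactants: 5 (R)-tert-butyl[(6-iodo-3-methylhex-1-en-3-yl)oxy]dimethylsilane
Product: 7 (R)-5-(tert-butyldimethylsilyloxy)-5-methylhept-6-enoic acid, via hexenyllithium 6 (not isolated)
Conditions: t-BuLi (2.1 equiv), pentane–Et2O, −78 °C; dry CO2, −78 °C; cold 0.5 M HCl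
Reagents that add atoms: carbon dioxide, O=C=O
Why: Lithium–iodine exchange followed by carboxylation of the organolithium adds C8, the one carbon by which the linalool fragment is too short; at −78 °C 5-exo carbolithiation of 6 onto the vinyl group is too slow to compete.

Step 5
Reactants: 8 β-cyclocitral
Product: 9 β-cyclogeraniol, (2,6,6-trimethylcyclohex-1-en-1-yl)methanol
Conditions: NaBH4, MeOH, 0 °C
Reagents that add atoms: none
Why: 1,2-Reduction of the hindered enal with borohydride gives the primary allylic alcohol whose CH2 is C6.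

Step 6
Reactants: 7 (R)-5-(tert-butyldimethylsilyloxy)-5-methylhept-6-enoic acid; 9 β-cyclogeraniol
Product: 10 (2,6,6-trimethylcyclohex-1-en-1-yl)methyl (R)-5-(tert-butyldimethylsilyloxy)-5-methylhept-6-enoate
Conditions: DCC, DMAP (cat.), CH2Cl2, 0 °C to rt
Reagents that add atoms: none
Why: Steglich esterification joins the two fragments through the future O7 under conditions that touch neither alkene nor silyl ether.

Step 7
Reactants: 10 β-cyclogeranyl ester
Product: 12 (2R,5R)-5-(tert-butyldimethylsilyloxy)-5-methyl-2-[(1R)-1,3,3-trimethyl-2-methylidenecyclohexyl]hept-6-enoic acid, via boron ketene acetal 11 (not isolated)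
Conditions: trans-2-bromo-1,3-bis[3,5-bis(trifluoromethyl)phenylsulfonyl]-4,5-diphenyl-1,3,2-diazaborolidine (1.2 equiv, the one enantiomer that gives 12), i-Pr2NEt, CH2Cl2, −78 °C; then −20 °C to rt; aqueous work-up
Reagents that add atoms: none
Why: Enantioselective Ireland–Claisen rearrangement: soft enolisation in CH2Cl2 with the hindered amine should place C11 cis to the O–B bond, the chair [3,3] shift then joins C9 to the fully substituted C10 with H-9 anti to C20, and the C2-symmetric boron ligand selects the alkene face and so the absolute configuration of both new centres.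

Step 8
Reactants: 12 Claisen acid
Product: 13 allyl ester of 12
Conditions: allyl bromide, K2CO3, DMF, rt
Reagents that add atoms: allyl bromide, C=CCBr
Why: Carboxylate O-alkylation (SN2) bypasses the hindered C8 carbonyl and masks the acid, which would otherwise open the epoxide of step 9 at C5 to a γ-lactone; the allyl group can be removed later under neutral conditions.

Step 9
Reactants: 13 allyl ester
Product: 14 allyl ester 5,6-spiro-epoxide, epoxide oxygen on the β face (cis to C20)
Conditions: mCPBA (1.05 equiv), NaHCO3, CH2Cl2, 0 °C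
Reagents that add atoms: 3-chloroperbenzoic acid, O=C(OO)c1cccc(Cl)c1
Why: Prilezhaev epoxidation picks the 1,1-disubstituted C5=C6 bond over the two monosubstituted, inductively deactivated alkenes, and the peracid should approach anti to the bulky C9 branch on the neighbouring quaternary C10, that is on the face of the C20 methyl group, which sets C5.

Step 10
Reactants: 14 spiro-epoxide
Product: 15 allyl ester aldehyde (5α-H; formyl carbon C6 cis to C20 and trans to C9)
Conditions: MeAl(OC6H2-4-Br-2,6-t-Bu2)2 (20 mol %), CH2Cl2, −78 to −40 °C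
Reagents that add atoms: none
Why: Meinwald rearrangement: the bulky aluminium Lewis acid opens the epoxide at tertiary C5 and a hydride moves from C6 to C5 anti to the leaving oxygen, so H-5 ends on the α face (cis to C9) and C6 cis to C20, the relationship of a trans ring fusion, without a hydroboration that the vinyl group could not survive.

Step 11
Reactants: 15 allyl ester aldehyde
Product: 16 aldehyde acid (C6 aldehyde, C8 acid, 5α-H, 9α-H, 10β-CH3; in equilibrium with its lactol)
Conditions: Pd(PPh3)4 (3 mol %), N-methylaniline, THF, rt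
Reagents that add atoms: none
Why: Tsuji–Trost deallylation with zerovalent palladium and a soft amine acceptor frees the hindered acid under neutral conditions, so C5 next to the aldehyde and C9 next to the acid are not epimerised.

Step 12
Reactants: 16 aldehyde acid
Product: 17 (13R)-13-(tert-butyldimethylsilyloxy)-6α-methoxy-7-oxa-17-norlabd-14-en-8-one (trans-fused methoxy lactone)
Conditions: PPTS (cat.), MeOH, 40 °C; then toluene, 60 °C, reduced pressure (removal of MeOH)
Reagents that add atoms: methanol, CO
Why: Acid-catalysed pseudo-ester formation: the methanol hemiacetal of the C6 aldehyde lactonises onto the C8 acid (whose own Fischer esterification is slow for steric reasons), closing the trans-fused oxa ring B with the methoxy group equatorial (6α), away from C20 and the 4β-methyl group; this centre is erased in step 14.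

Step 13
Reactants: 17 methoxy lactone
Product: 18 (13R)-13-(tert-butyldimethylsilyloxy)-6α-methoxy-8-methylidene-7-oxa-17-norlabd-14-ene (methyl pyranoside; the methylidene carbon is the future C7)
Conditions: Cp2TiMe2 (2.5 equiv), toluene, 70 °C, dark; filtration through basic alumina
Reagents that add atoms: dimethyltitanocene, C[Ti](C)(C1C=CC=C1)C1C=CC=C1
Why: Petasis methylenation converts the lactone carbonyl into the exocyclic enol ether and brings in C7; the reagent is non-basic and tolerates the acetal, the silyl ether and the epimerisable C9.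

Step 14
Reactants: 18 methyl pyranoside enol ether
Product: 20 (13R)-13-(tert-butyldimethylsilyloxy)-6α-hydroxy-17-norlabd-14-en-8-one, via mercurio keto aldehyde 19 (not isolated)
Conditions: Hg(OCOCF3)2 (10 mol %), acetone–H2O 2:1, 0 °C to rt
Reagents that add atoms: water, O
Why: Divalent mercury and water add across the electron-rich C8=C7 enol ether, and the C8 hemiketal collapses to the C8 ketone with mercury on C7 while O7 stays on C6, whose hemiacetal loses methanol to give aldehyde 19. The C7 mercury enolate then attacks the C6 aldehyde, forming C6–C7 and returning the mercury salt; this is the Ferrier carbocyclisation of 6-deoxyhex-5-enopyranosides applied to a terpenoid oxadecalin with the same enol ether, ring oxygen and acetal array. Ring B closes in the 6-(enolendo)-exo-trig mode, because both enolate carbons C7 and C8 end up inside the new ring. C6, the only new stereocentre, is set in a chair transition state built on the fixed C5, C9 and C10 centres: an axial 6β oxygen would be syn-axial to C20 and to the 4β-methyl group, so the aldehyde oxygen should turn to the equatorial 6α side, even though sugar substrates often give the axial carbinol through mercury bridging of the two oxygens. The step needs chemoselectivity between the enol ether and the C14=C15 vinyl group; the enol ether is far more nucleophilic, the vinyl group is monosubstituted and deactivated by the allylic silyloxy group, and the catalytic loading at or below room temperature keeps it untouched. The medium is only weakly acidic, so the tertiary silyl ether and the C5, C9, C10 and C13 centres are preserved.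

Step 15
Reactants: 20 6α-hydroxy ketone
Product: 21 (13R)-13-(tert-butyldimethylsilyloxy)-6α-(triethylsilyloxy)-17-norlabd-14-en-8-one
Conditions: TESOTf, 2,6-lutidine, CH2Cl2, −78 °C
Reagents that add atoms: triethylsilyl triflate, CC[Si](CC)(CC)OS(=O)(=O)C(F)(F)F
Why: O-Silylation at low temperature protects the β-hydroxy ketone against retro-aldol cleavage, elimination and protonolysis of the titanium reagent in step 16.

Step 16
Reactants: 21 6-O-TES ketone
Product: 22 (13R)-13-(tert-butyldimethylsilyloxy)-6α-(triethylsilyloxy)labda-8(17),14-diene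
Conditions: Cp2TiMe2 (3 equiv), toluene, 70 °C, dark
Reagents that add atoms: dimethyltitanocene, C[Ti](C)(C1C=CC=C1)C1C=CC=C1
Why: Petasis methylenation of the hindered C8 ketone brings in C17 without the basic conditions of a Wittig reaction, which would eliminate the β-silyloxy group.

Step 17
Reactants: 22 8(17),14-diene
Product: 23 (13R)-8α,17-epoxy-13-(tert-butyldimethylsilyloxy)-6α-(triethylsilyloxy)labd-14-ene
Conditions: mCPBA (1.05 equiv), NaHCO3, CH2Cl2, 0 °C
Reagents that add atoms: 3-chloroperbenzoic acid, O=C(OO)c1cccc(Cl)c1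
Why: Prilezhaev epoxidation of the 1,1-disubstituted C8=C17 bond in preference to the vinyl group; the β face is closed by the axial C20 methyl group, so oxygen is delivered to the α face and C8 is set.

Step 18
Reactants: 23 8α,17-epoxide
Product: 24 (13R)-13-(tert-butyldimethylsilyloxy)-6α-(triethylsilyloxy)labd-14-en-8α-ol
Conditions: LiAlH4, THF, 0 to 50 °C; aqueous NaOH work-up
Reagents that add atoms: none
Why: Hydride opening of the epoxide at the primary C17 (SN2) leaves the C8–O bond untouched and gives the equatorial 8α tertiary alcohol with the 8β-methyl group, whereas direct methyl addition to the ketone would give the opposite epimer.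

Step 19
Reactants: 24 bis-silyl ether
Product: 25 (13R)-labd-14-ene-6α,8α,13-triol (6α-hydroxysclareol)
Conditions: TBAF (excess), THF, 55 °C
Reagents that add atoms: none
Why: Fluoride-mediated desilylation removes both silyl ethers under non-acidic conditions that spare the tertiary allylic alcohol.

Step 20
Reactants: 25 triol; 26 angelic acid
Product: 28 (13R)-6α-angeloyloxylabd-14-ene-8α,13-diol (target), via mixed anhydride 27 (not isolated)
Conditions: 26, 2,4,6-Cl3C6H2COCl, Et3N, toluene, rt; then 25, 75 °C
Reagents that add atoms: none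
Why: Yamaguchi-type mixed-anhydride acylation without a nucleophilic catalyst transfers the angeloyl group without Z to E isomerisation, and only the secondary equatorial 6α-OH reacts because the 8- and 13-hydroxy groups are tertiary.

## Compound list
1 | (R)-(−)-linalool | C=C[C@](C)(O)CCC=C(C)C | starting material
2 | (R)-linalool TBS ether | C=C[C@](C)(O[Si](C)(C)C(C)(C)C)CCC=C(C)C | intermediate
3 | (R)-4-(tert-butyldimethylsilyloxy)-4-methylhex-5-enal | C=C[C@](C)(O[Si](C)(C)C(C)(C)C)CCC=O | intermediate
4 | (R)-4-(tert-butyldimethylsilyloxy)-4-methylhex-5-en-1-ol | C=C[C@](C)(O[Si](C)(C)C(C)(C)C)CCCO | intermediate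
5 | (R)-tert-butyl[(6-iodo-3-methylhex-1-en-3-yl)oxy]dimethylsilane | C=C[C@](C)(O[Si](C)(C)C(C)(C)C)CCCI | intermediate
6 | (R)-4-(tert-butyldimethylsilyloxy)-4-methylhex-5-enyllithium | C=C[C@](C)(O[Si](C)(C)C(C)(C)C)CCC[Li] | intermediate
7 | (R)-5-(tert-butyldimethylsilyloxy)-5-methylhept-6-enoic acid | C=C[C@](C)(O[Si](C)(C)C(C)(C)C)CCCC(=O)O | intermediate
8 | β-cyclocitral | CC1=C(C=O)C(C)(C)CCC1 | starting material
9 | β-cyclogeraniol | CC1=C(CO)C(C)(C)CCC1 | intermediate
10 | β-cyclogeranyl (R)-5-(tert-butyldimethylsilyloxy)-5-methylhept-6-enoate | C=C[C@](C)(O[Si](C)(C)C(C)(C)C)CCCC(=O)OCC1=C(C)CCCC1(C)C | intermediate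
11 | boron ketene acetal of 10 (C9=C8, C11 cis to O–B, boron bound to the trans-bis-sulfonamide, whose configuration is not encoded in the SMILES) | C=C[C@](C)(O[Si](C)(C)C(C)(C)C)CC/C=C(/OCC1=C(C)CCCC1(C)C)OB1N(S(=O)(=O)c2cc(C(F)(F)F)cc(C(F)(F)F)c2)C(c2ccccc2)C(c2ccccc2)N1S(=O)(=O)c1cc(C(F)(F)F)cc(C(F)(F)F)c1 | intermediate
12 | Claisen acid, (9R,10R,13R), C5=C6 methylene | C=C[C@](C)(O[Si](C)(C)C(C)(C)C)CC[C@@H](C(=O)O)[C@@]1(C)CCCC(C)(C)C1=C | intermediate
13 | allyl ester of 12 | C=C[C@](C)(O[Si](C)(C)C(C)(C)C)CC[C@@H](C(=O)OCC=C)[C@@]1(C)CCCC(C)(C)C1=C | intermediate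
14 | allyl ester 5,6-spiro-epoxide, oxygen cis to C20 | C=C[C@](C)(O[Si](C)(C)C(C)(C)C)CC[C@@H](C(=O)OCC=C)[C@@]1(C)CCCC(C)(C)[C@@]12CO2 | intermediate
15 | allyl ester C6 aldehyde, 5α-H | C=C[C@](C)(O[Si](C)(C)C(C)(C)C)CC[C@@H](C(=O)OCC=C)[C@@]1(C)CCCC(C)(C)[C@@H]1C=O | intermediate
16 | aldehyde acid (C6 aldehyde, C8 acid) | C=C[C@](C)(O[Si](C)(C)C(C)(C)C)CC[C@@H](C(=O)O)[C@@]1(C)CCCC(C)(C)[C@@H]1C=O | intermediate
17 | 6α-methoxy-7-oxa-17-norlabd-14-en-8-one, 13-O-TBS | C=C[C@](C)(O[Si](C)(C)C(C)(C)C)CC[C@@H]1[C@@]2(C)CCCC(C)(C)[C@@H]2[C@@H](OC)OC1=O | intermediate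
18 | 6α-methoxy-8-methylidene-7-oxa-17-norlabd-14-ene, 13-O-TBS | C=C[C@](C)(O[Si](C)(C)C(C)(C)C)CC[C@@H]1[C@@]2(C)CCCC(C)(C)[C@@H]2[C@@H](OC)OC1=C | intermediate
19 | C7-mercurated keto aldehyde (C8 ketone with CH2HgOCOCF3, C6 aldehyde) | C=C[C@](C)(O[Si](C)(C)C(C)(C)C)CC[C@@H](C(=O)C[Hg]OC(=O)C(F)(F)F)[C@@]1(C)CCCC(C)(C)[C@@H]1C=O | intermediate
20 | 6α-hydroxy-17-norlabd-14-en-8-one, 13-O-TBS | C=C[C@](C)(O[Si](C)(C)C(C)(C)C)CC[C@@H]1[C@@]2(C)CCCC(C)(C)[C@@H]2[C@@H](O)CC1=O | intermediate
21 | 6α-O-TES, 13-O-TBS 17-nor-8-ketone | C=C[C@](C)(O[Si](C)(C)C(C)(C)C)CC[C@@H]1[C@@]2(C)CCCC(C)(C)[C@@H]2[C@@H](O[Si](CC)(CC)CC)CC1=O | intermediate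
22 | 6α-O-TES, 13-O-TBS labda-8(17),14-diene | C=C[C@](C)(O[Si](C)(C)C(C)(C)C)CC[C@@H]1[C@@]2(C)CCCC(C)(C)[C@@H]2[C@@H](O[Si](CC)(CC)CC)CC1=C | intermediate
23 | 8α,17-epoxide of 22 | C=C[C@](C)(O[Si](C)(C)C(C)(C)C)CC[C@@H]1[C@@]2(C)CCCC(C)(C)[C@@H]2[C@@H](O[Si](CC)(CC)CC)C[C@]13CO3 | intermediate
24 | 6α-O-TES, 13-O-TBS labd-14-en-8α-ol | C=C[C@](C)(O[Si](C)(C)C(C)(C)C)CC[C@@H]1[C@@]2(C)CCCC(C)(C)[C@@H]2[C@@H](O[Si](CC)(CC)CC)C[C@@]1(C)O | intermediate
25 | (13R)-labd-14-ene-6α,8α,13-triol | C=C[C@](C)(O)CC[C@@H]1[C@@]2(C)CCCC(C)(C)[C@@H]2[C@@H](O)C[C@@]1(C)O | intermediate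
26 | angelic acid, (Z)-2-methylbut-2-enoic acid | C/C=C(/C)C(=O)O | starting material
27 | angelic 2,4,6-trichlorobenzoic anhydride | C/C=C(/C)C(=O)OC(=O)c1c(Cl)cc(Cl)cc1Cl | intermediate
28 | (13R)-6α-angeloyloxylabd-14-ene-8α,13-diol | C=C[C@](C)(O)CC[C@@H]1[C@@]2(C)CCCC(C)(C)[C@@H]2[C@@H](OC(=O)/C(C)=C\C)C[C@@]1(C)O | target

## Step count and risks
Total step count: 20. Longest linear sequence: 19 (steps 1–4 and 6–20).

**Step 14.**
- What may go wrong: the enol ether or the C7–Hg bond may be protonated before C–C bond formation, giving hydrolysis without ring closure. The aldehyde may react in the mercury-bridged arrangement that puts oxygen axial. The aldol may also lose water.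
- Fallback: it sets out from 18 and returns at 20. Mild aqueous acid (PPTS, acetone–water) hydrolyses enol ether and acetal to keto aldehyde F1. Pyrrolidinium acetate in toluene closes F1 by intramolecular aldol condensation to enone F2. Copper-catalysed conjugate borylation (CuCl, NaOt-Bu, DPEphos, B2pin2, MeOH, THF) should add boron to C6 from the α face, away from C20 and the 4β-methyl group, giving 6α-boronate F3. NaBO3·4H2O oxidises the C–B bond with retention to 20.

**Step 7.**
- What may go wrong: the [3,3] shift at the tetrasubstituted alkene may be too slow at the temperatures the boron ketene acetal tolerates. Material may leak through a boat arrangement or the other enolate geometry, which affects C9. Face selection may be incomplete, and the bromoborane may attack the tertiary allylic silyl ether.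
- Fallback: it sets out from 10 and returns at 12, and replaces reagent control by separation based on the resident C13 centre. LDA in THF–DMPU followed by TBSCl gives silyl ketene acetal F4. Refluxing toluene drives the thermal Ireland–Claisen shift to silyl ester F5 together with its ring-antipodal partner, silyl ester F6. K2CO3 in aqueous methanol frees 12 and diastereomeric acid F7. Because C13 is fixed, these two acids are diastereomers and are parted by chromatography or crystallisation.

**Step 10.**
- What may go wrong: the ester carbonyl may participate at the cationic C5. A methyl group may migrate from C4 or C10. Stereochemical fidelity may be lost, or the epoxide of step 9 may have formed on the other face, which would give the wrong C5 epimer.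
- Fallback: it sets out from 14 and returns at 15. Trivalent titanium (Cp2TiCl2, Mn, THF) with 1,4-cyclohexadiene opens the epoxide homolytically to the tertiary C5 radical, so no cation is involved. The hydrogen atom is taken up on the more open face, giving primary alcohol F8. F8 is oxidised at once with Dess–Martin periodinane to 15.
- Why it is complementary: the radical route places hydrogen on the face a reagent reaches most easily, whereas step 10 places it opposite to that face. The two routes therefore have opposite stereochemical demands, and one of them fits whichever facial bias the ring shows.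

Further compounds
F1 | step 14 | keto aldehyde (C8 methyl ketone, C6 aldehyde, 13-O-TBS) | C=C[C@](C)(O[Si](C)(C)C(C)(C)C)CC[C@@H](C(C)=O)[C@@]1(C)CCCC(C)(C)[C@@H]1C=O
F2 | step 14 | enone, 13-O-TBS 17-norlabda-6,14-dien-8-one | C=C[C@](C)(O[Si](C)(C)C(C)(C)C)CC[C@@H]1[C@@]2(C)CCCC(C)(C)[C@@H]2C=CC1=O
F3 | step 14 | 6α-boronate, 6α-(pinacolatoboryl)-17-norlabd-14-en-8-one 13-O-TBS | C=C[C@](C)(O[Si](C)(C)C(C)(C)C)CC[C@@H]1[C@@]2(C)CCCC(C)(C)[C@@H]2[C@@H](B2OC(C)(C)C(C)(C)O2)CC1=O
F4 | step 7 | silyl ketene acetal of 10 (C11 cis to OSi) | C=C[C@](C)(O[Si](C)(C)C(C)(C)C)CC/C=C(/OCC1=C(C)CCCC1(C)C)O[Si](C)(C)C(C)(C)C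
F5 | step 7 | silyl ester (TBS ester of 12) | C=C[C@](C)(O[Si](C)(C)C(C)(C)C)CC[C@@H](C(=O)O[Si](C)(C)C(C)(C)C)[C@@]1(C)CCCC(C)(C)C1=C
F6 | step 7 | silyl ester of the (9S,10S,13R) diastereomer | C=C[C@](C)(O[Si](C)(C)C(C)(C)C)CC[C@H](C(=O)O[Si](C)(C)C(C)(C)C)[C@]1(C)CCCC(C)(C)C1=C
F7 | step 7 | diastereomeric acid, (9S,10S,13R) | C=C[C@](C)(O[Si](C)(C)C(C)(C)C)CC[C@H](C(=O)O)[C@]1(C)CCCC(C)(C)C1=C
F8 | step 10 | primary alcohol (allyl ester, C6 hydroxymethyl, 5α-H) | C=C[C@](C)(O[Si](C)(C)C(C)(C)C)CC[C@@H](C(=O)OCC=C)[C@@]1(C)CCCC(C)(C)[C@@H]1CO
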